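## The problem

The target is a chamigrane. Its two six-membered rings share the quaternary spiro carbon C6, which lies between a second quaternary carbon (C7, gem-dimethyl) and the fully substituted alkene carbon C11, so the bonds around C6 are the most congested in the molecule. There are four stereocentres: C6, the secondary bromide C8 in ring A, and the C2/C3 pair of ring B, a trans bromohydrin with a tertiary alcohol.

C6 is the only centre common to both rings. In the ring B chair the bulky C7 branch is equatorial and C11 with its methyl is axial, so C6 can steer reagents on the C2=C3 faces and control C2 and C3. It distinguishes the two faces of ring A only through the remote C1 and C5 methylenes, so C8 needs reagent control.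

The C8 bromide is neopentylic: it cannot be made by SN2 displacement and is lost by E2 or Wagner–Meerwein shift on ionisation. The bromohydrin does not tolerate strong base or reducing metals. The C10=C11 alkene is protonated by strong acid to a cation that the skeleton traps transannularly.

The key step rests on one structural match. The triad C6–C7(Me)2–C11(Me) is the C8a–C8–C4a unit of thujopsene (1), whose vinylcyclopropane already holds C1, C2, C3 with its methyl, and C4. Only the C5–C6 bond is missing, and C5 sits on the neighbouring carbon, from where a 1,2-shift can deliver it.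

## Retrosynthesis

**14 ⇒ 13.** The C2–Br and C3–O bonds are cut together, leading back to the ring B alkene of (6S,8R)-8-bromo-α-chamigrene (13). Anti addition of Br+ and water gives the trans relationship by itself, and the Markovnikov rule puts oxygen on C3. The electrophile takes the open face (syn to C7) and water the other, which is the target's pattern. Compound 13 has two stereocentres and two heteroatoms fewer. The forward step must prefer the ring B alkene over the shielded ring A alkene.

**13 ⇒ 11.** No skeletal bond is cut; the C2=C3 alkene is traced back to epoxide 11, which masks it during the work on ring A. A mask is needed because allylic oxidation at C9 cannot tell that methylene from the allylic C1 and C4 methylenes of ring B. An epoxide costs one step on and one off, against two and three for a diol acetonide, and its configuration is irrelevant. The forward deoxygenation must spare the C8 bromide.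

**11 ⇒ 9 (through 10).** The C8–Br bond is cut to a C8–B bond of opposite configuration. Substitution of an alcohol would require SN2 attack at a neopentyl carbon. Electrophilic bromination of the boronate complex 10 with inversion forms the bond without that displacement and without a cation next to C7. The forward step must stay polar (no radical leak) to transfer the configuration.

**9 ⇒ 7 + 8.** The C8–B and C9–H bonds are cut, giving diene 7 and bis(pinacolato)diboron (8). Copper places boron at a diene terminus. C11 is fully substituted, so only C8 is available, and protonation at C9 keeps the C10=C11 alkene. The precursor has one stereocentre fewer; the forward step needs a chiral ligand to choose the C8 face.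

**7 ⇒ 6 ⇒ 4 (through 5).** The C8=C9 alkene is traced to dienyl triflate 6 and then to enone 4 through its kinetic enolate 5. A hydrazone-based olefination would expose the epoxide to excess alkyllithium; one equivalent of amide base at low temperature and a neutral palladium reduction do not. The forward steps need α′ (C8) rather than γ deprotonation.

**4 ⇒ 3.** The C9=O bond is cut to the C9 methylene of 3. With ring B masked this is the only allylic methylene, and it is the handle through which unactivated C8 becomes reachable.

**3 ⇒ 2.** The two epoxide C–O bonds are cut to the ring B alkene of (6R)-α-chamigrene (2). The forward step must select the less hindered of two trisubstituted alkenes.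

**2 ⇒ 1.** The C5–C6 bond is cut and C5 is returned to C11 while the C2–C6 cyclopropane bond is re-formed, which gives (−)-thujopsene (1). No other cut removes the spiro centre, ring B and the quaternary triad in one operation, and 1 is a bulk terpene with all fifteen carbons. The forward step must open the cyclopropane toward C6, migrate the ring methylene rather than the methyl, and stop at 2.

## Roads not taken

**Alternative 1:** The cut runs through ring A at C9–C10 and C8–Br. The α-bromo-β-keto ester A1, bound to Mg(ClO4)2 and a chiral bisoxazoline and initiated with BEt3/O2, would cyclise through its C10 radical onto the terminal vinyl carbon, and the C8 radical would take up bromine to give A2.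
- Merits: ring A, the neopentylic C–Br bond and the C8 configuration arise in one catalytic step. Here this road is better than the chosen plan, which spends steps 4 to 7 on C8 and relies on an invertive bromodeboronation.
- Weak points: in A2 the spiro carbon bears two identical ring B arms and is not yet a stereocentre, so C6 must later be defined by desymmetrising ring B relative to C8, two atoms away. The C11 carbonyl, flanked by the spiro carbon, must become the C(Me)=C10 alkene and the ester must go while a base-sensitive bromide is present. Ring B still needs its methyl carbinol and bromide. Six-membered closure must beat five-membered closure, and A1 itself needs several steps.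
- Comparison: against the direct C–Br formation, the chosen plan takes the spiro configuration from the chiral pool in one step and needs nine steps in all.

**Alternative 2:** The cut is C6–C11. Zerovalent palladium from Pd(OAc)2 and a biaryl phosphine would insert into the alkenyl C–Br bond of phenol A3, and the para carbon of the phenoxide (K2CO3) would attack to give spirodienone A4.
- Merits: convergent and catalytic. It delivers the ring A diene that the chosen route reaches only at 7 after five steps, needs no mask, and offers a C3 carbonyl for the methyl carbinol. In access to the diene it is better.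
- Weak points: A4 is achiral, so C6 must be created by desymmetrising two enone arms that differ only through C7 versus C11. The bond joins a fully substituted alkenyl carbon to a carbon next to the gem-dimethyl group, and A3 must hold a Z,Z-diene. The cross-conjugated dienone is prone to dienone–phenol rearrangement. C8 still needs the same boron chemistry as here.
- Comparison: the chosen plan pays for its mask with two steps but gets the absolute configuration at C6 at no cost.

**Alternative 3:** The cut is C2–C3. A chiral amine would form an enamine at the internal methylene of one 3-oxobutyl arm of diketone A5, which would add to the ketone of the other arm to give A6.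
- Merits: C2, C3 and C6 are set in one catalytic step, with the tertiary alcohol formed directly in place. As a way to the ring B triad this is more economical than the chosen plan.
- Weak points: A6 carries an acetyl group where bromine is needed, so a Baeyer–Villiger oxidation, hydrolysis and a substitution must follow. A5 already contains the quaternary C6 between C7 and C11 and the C8 bromide, so the two hardest features are moved into the precursor. The acceptor is an unactivated methyl ketone (reversible aldol), and the enamine may form at the methyl group.
- Comparison: the chosen plan sets C2 and C3 in its last step with bromine directly in place, and makes the C6 environment in step 1.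

Key step: step 1

Assumption: the antipode of the bisphosphine in step 6 that delivers boron to the required C8 face cannot be derived safely from models of unhindered cyclohexadienes; the (S,S) ligand is written, and its mirror image is to be used if the first run shows the opposite sense.

Step 1
Reactants: 1 (−)-thujopsene
Product: 2 (6R)-3,7,7,11-tetramethylspiro[5.5]undeca-2,10-diene (α-chamigrene)
Conditions: TsOH (anhydrous, 5 mol %), benzene, 4 Å MS, 25 °C, GC control; Et3N quench
Reagents that add atoms: none
Why: Protonation of the alkene at its CH carbon (future C4) gives a tertiary cyclopropylcarbinyl cation at C3, and the C2–C6 cyclopropane bond opens because it alone leads to a tertiary homoallylic cation, releasing ring strain and creating the C2=C3 alkene. The ring methylene C5 on the neighbouring angular carbon then migrates to C6 (Wagner–Meerwein 1,2-alkyl shift), so ring B is closed by contraction of the seven-membered ring of the opened cation and not by a cyclisation, and the new tertiary cation at C11 loses a proton from C10 to give the endocyclic C10=C11 alkene. The closest known reaction type is the acid-induced cyclopropylcarbinyl-to-homoallyl opening followed by a 1,2-shift, the thujopsane-to-chamigrane terpene rearrangement. C6 is the only new stereocentre and is controlled by the C4a (future C11) configuration of 1: the six-membered ring that contains both C5 and the breaking cyclopropane bond holds C5 on the face of C6 from which that bond departs, so C5 enters that lobe and (1aS,4aS,8aS)-1 is relayed to (6R)-2 while the C11 centre is destroyed. The methylene is preferred to the methyl as migrating group (higher migratory aptitude, relief of cycloheptene strain), exclusion of water suppresses capture of the C6 cation as the tertiary alcohol, and catalytic acid in an apolar solvent with early quench limits exocyclic proton loss and re-protonation of 2, which would lead to tricyclic olefins by attack of C2=C3 on the C11 cation.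

Step 2
Reactants: 2 (6R)-3,7,7,11-tetramethylspiro[5.5]undeca-2,10-diene
Product: 3 (2S,3R,6R)-2,3-epoxy-3,7,7,11-tetramethylspiro[5.5]undec-10-ene (oxygen on the ring B face syn to C7)
Conditions: mCPBA (1.05 equiv), NaHCO3, CH2Cl2, −20 → 0 °C
Reagents that add atoms: mCPBA, O=C(OO)c1cccc(Cl)c1
Why: Prilezhaev epoxidation; the ring B alkene is the less shielded of the two trisubstituted alkenes because C10=C11 is flanked by the spiro carbon and, one bond further, the gem-dimethyl carbon. Attack anti to pseudoaxial C11 should put oxygen syn to C7, a configuration that is erased again in step 8.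

Step 3
Reactants: 3 (2S,3R,6R)-2,3-epoxy-3,7,7,11-tetramethylspiro[5.5]undec-10-ene
Product: 4 (2S,3R,6R)-2,3-epoxy-3,7,7,11-tetramethylspiro[5.5]undec-10-en-9-one
Conditions: CrO3, 3,5-dimethylpyrazole, CH2Cl2, −20 °C
Reagents that add atoms: chromium trioxide, O=[Cr](=O)=O
Why: Allylic oxidation with the CrO3–3,5-dimethylpyrazole complex; C9 is the only allylic methylene once ring B is masked, and oxygen delivered to tertiary C11 would transpose to C9 before oxidation, so the β-methyl enone should result. The epoxide is inert to the neutral chromium reagent.

Step 4
Reactants: 4 (2S,3R,6R)-2,3-epoxy-3,7,7,11-tetramethylspiro[5.5]undec-10-en-9-one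
Product: 6 (2S,3R,6S)-2,3-epoxy-3,7,7,11-tetramethylspiro[5.5]undeca-8,10-dien-9-yl trifluoromethanesulfonate, via lithium dienolate 5 (not isolated)
Conditions: LDA (1.1 equiv), THF, −78 °C; then PhNTf2, −78 → 0 °C
Reagents that add atoms: N-phenylbis(trifluoromethanesulfonimide), O=S(=O)(N(c1ccccc1)S(=O)(=O)C(F)(F)F)C(F)(F)F
Why: Kinetic deprotonation of the isophorone-type enone occurs at the α′ methylene C8 (cross-conjugated enolate), and O-sulfonylation fixes the C8=C9 double bond. One equivalent of amide base at −78 °C leaves the epoxide alone.

Step 5
Reactants: 6 (2S,3R,6S)-2,3-epoxy-3,7,7,11-tetramethylspiro[5.5]undeca-8,10-dien-9-yl trifluoromethanesulfonate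
Product: 7 (2S,3R,6S)-2,3-epoxy-3,7,7,11-tetramethylspiro[5.5]undeca-8,10-diene
Conditions: Pd(OAc)2 (5 mol %), PPh3, Bu3N, HCO2H, DMF, 60 °C
Reagents that add atoms: none
Why: Palladium-catalysed formate reduction of an enol triflate (oxidative addition, formate exchange, decarboxylation, C–H reductive elimination) replaces OTf by H and gives the ring A 1,3-diene under conditions too mild to open the remote epoxide.

Step 6
Reactants: 7 (2S,3R,6S)-2,3-epoxy-3,7,7,11-tetramethylspiro[5.5]undeca-8,10-diene; 8 bis(pinacolato)diboron
Product: 9 2-[(2S,3R,6R,8S)-2,3-epoxy-3,7,7,11-tetramethylspiro[5.5]undec-10-en-8-yl]-4,4,5,5-tetramethyl-1,3,2-dioxaborolane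
Conditions: CuCl (5 mol %), (S,S)-QuinoxP* (5 mol %), NaOt-Bu (10 mol %), MeOH (2 equiv), THF, 0 °C
Reagents that add atoms: none
Why: Copper-catalysed protoboration of a cyclic 1,3-diene: the boryl copper adds boron to the diene terminus C8 (the other terminus C11 is fully substituted) and copper to C9, and methanol protonates the allylcopper at C9, which keeps the trisubstituted C10=C11 alkene. The ring A faces differ only through the remote C1 and C5 methylenes, so the C8 centre (S) is set by the chiral bisphosphine on copper.

Step 7
Reactants: 9 2-[(2S,3R,6R,8S)-2,3-epoxy-3,7,7,11-tetramethylspiro[5.5]undec-10-en-8-yl]-4,4,5,5-tetramethyl-1,3,2-dioxaborolane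
Product: 11 (2S,3R,6S,8R)-8-bromo-2,3-epoxy-3,7,7,11-tetramethylspiro[5.5]undec-10-ene, via lithium aryl boronate complex 10 (not isolated)
Conditions: 3,5-(CF3)2C6H3Br, n-BuLi, THF, −78 °C; add 9; then NBS, −78 °C → rt
Reagents that add atoms: N-bromosuccinimide, O=C1CCC(=O)N1Br
Why: The electron-poor aryllithium gives a boronate complex whose C8–B bond is attacked by NBS at carbon from the rear (SE2 with inversion), turning the (8S)-boronate into the (8R)-bromide without a carbocation or an SN2 displacement at the neopentyl centre. The electron-poor aryl group disfavours single-electron oxidation, and the hindered ring A alkene and the epoxide should not compete for NBS at −78 °C.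

Step 8
Reactants: 11 (2S,3R,6S,8R)-8-bromo-2,3-epoxy-3,7,7,11-tetramethylspiro[5.5]undec-10-ene
Product: 13 (6S,8R)-8-bromo-3,7,7,11-tetramethylspiro[5.5]undeca-2,10-diene, via trans-iodohydrin 12 (not isolated)
Conditions: Zn dust, NaI, NaOAc, AcOH, 20 °C
Reagents that add atoms: none
Why: Cornforth deoxygenation: iodide opens the protonated epoxide anti to the iodohydrin, zinc inserts into the C–I bond and β-elimination returns the C2=C3 alkene, so both sp3 centres of the mask vanish. The unactivated neopentyl bromide and the ring A alkene should not be reduced by zinc in buffered acetic acid at room temperature.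

Step 9
Reactants: 13 (6S,8R)-8-bromo-3,7,7,11-tetramethylspiro[5.5]undeca-2,10-diene
Product: 14 (2S,3S,6S,8R)-2,8-dibromo-3,7,7,11-tetramethylspiro[5.5]undec-10-en-3-ol
Conditions: NBS (1.05 equiv), THF–H2O (3:1), 0 °C, dark
Reagents that add atoms: N-bromosuccinimide, O=C1CCC(=O)N1Br; water, O
Why: Bromohydrin formation: NBS delivers Br+ to the more accessible ring B alkene on the face syn to equatorial C7 (anti to axial C11 and its methyl), and water opens the bromonium ion at tertiary C3 from the opposite face (Markovnikov, anti). This sets C2 (S) and C3 (S) as the trans bromohydrin with Br cis to the C3 methyl, while the ring A alkene is shielded by its two quaternary neighbours.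

**Compound list**

1 | (−)-thujopsene, (1aS,4aS,8aS)-2,4a,8,8-tetramethyl-1,1a,4,4a,5,6,7,8-octahydrocyclopropa[d]naphthalene | CC1=CC[C@]2(C)CCCC(C)(C)[C@@]23C[C@@H]13 | starting material
2 | (6R)-3,7,7,11-tetramethylspiro[5.5]undeca-2,10-diene (α-chamigrene) | CC1=CCCC(C)(C)[C@]12CCC(C)=CC2 | intermediate
3 | (2S,3R,6R)-2,3-epoxy-3,7,7,11-tetramethylspiro[5.5]undec-10-ene | CC1=CCCC(C)(C)[C@]12CC[C@@]3(C)O[C@H]3C2 | intermediate
4 | (2S,3R,6R)-2,3-epoxy-3,7,7,11-tetramethylspiro[5.5]undec-10-en-9-one | CC1=CC(=O)CC(C)(C)[C@]12CC[C@@]3(C)O[C@H]3C2 | intermediate
5 | lithium (2S,3R,6S)-2,3-epoxy-3,7,7,11-tetramethylspiro[5.5]undeca-8,10-dien-9-olate | [Li+].CC1=CC([O-])=CC(C)(C)[C@]12CC[C@@]3(C)O[C@H]3C2 | intermediate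
6 | (2S,3R,6S)-2,3-epoxy-3,7,7,11-tetramethylspiro[5.5]undeca-8,10-dien-9-yl trifluoromethanesulfonate | CC1=CC(OS(=O)(=O)C(F)(F)F)=CC(C)(C)[C@]12CC[C@@]3(C)O[C@H]3C2 | intermediate
7 | (2S,3R,6S)-2,3-epoxy-3,7,7,11-tetramethylspiro[5.5]undeca-8,10-diene | CC1=CC=CC(C)(C)[C@]12CC[C@@]3(C)O[C@H]3C2 | intermediate
8 | bis(pinacolato)diboron | CC1(C)OB(OC1(C)C)B1OC(C)(C)C(C)(C)O1 | starting material
9 | 2-[(2S,3R,6R,8S)-2,3-epoxy-3,7,7,11-tetramethylspiro[5.5]undec-10-en-8-yl]-4,4,5,5-tetramethyl-1,3,2-dioxaborolane | CC1=CC[C@H](B4OC(C)(C)C(C)(C)O4)C(C)(C)[C@]12CC[C@@]3(C)O[C@H]3C2 | intermediate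
10 | lithium [3,5-bis(trifluoromethyl)phenyl][(2S,3R,6R,8S)-2,3-epoxy-3,7,7,11-tetramethylspiro[5.5]undec-10-en-8-yl](pinacolato)borate | [Li+].CC1=CC[C@H]([B-]4(OC(C)(C)C(C)(C)O4)c5cc(cc(c5)C(F)(F)F)C(F)(F)F)C(C)(C)[C@]12CC[C@@]3(C)O[C@H]3C2 | intermediate
11 | (2S,3R,6S,8R)-8-bromo-2,3-epoxy-3,7,7,11-tetramethylspiro[5.5]undec-10-ene | CC1=CC[C@@H](Br)C(C)(C)[C@]12CC[C@@]3(C)O[C@H]3C2 | intermediate
12 | (2R,3R,6S,8R)-8-bromo-2-iodo-3,7,7,11-tetramethylspiro[5.5]undec-10-en-3-ol | CC1=CC[C@@H](Br)C(C)(C)[C@]12CC[C@@](C)(O)[C@H](I)C2 | intermediate
13 | (6S,8R)-8-bromo-3,7,7,11-tetramethylspiro[5.5]undeca-2,10-diene | CC1=CC[C@@H](Br)C(C)(C)[C@]12CCC(C)=CC2 | intermediate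
14 | (2S,3S,6S,8R)-2,8-dibromo-3,7,7,11-tetramethylspiro[5.5]undec-10-en-3-ol | CC1=CC[C@@H](Br)C(C)(C)[C@]12CC[C@](C)(O)[C@@H](Br)C2 | target

**Step count and least certain steps**

Total: 9 steps. Longest linear sequence: 9 steps, from 1.

**Step 1 (key step).** The likely failure is over-isomerisation: exocyclic proton loss from the C11 cation, or re-protonation of 2 followed by transannular attack of C2=C3 on C11. Capture of the C6 cation by traces of water and methyl instead of methylene migration are further risks. All these cations lie on one surface, and 2 is not its lowest point.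
- Fallback: divide the event. From 1, HClO4 in aqueous dioxane deliberately traps the C6 cation as the crystalline tertiary alcohol widdrol F1, which is purified. F1 is then ionised with anhydrous oxalic acid in benzene under azeotropic removal of water, a weaker acid than is needed to protonate the alkenes of 2. The same C6 cation rearranges, and the route is rejoined at 2.

**Step 7.** Stereospecificity may be lost if the boronate complex is oxidised by single-electron transfer (radical bromination), or rear-side attack may be slow next to the gem-dimethyl carbon.
- Fallback: from 9, oxidation with NaBO3·4H2O in THF–water (retention) gives the (2S,3R,6S,8S)-8-alcohol F2. Appel bromination (CBr4, PPh3, CH2Cl2) with inversion rejoins the route at 11. Elimination toward C9 competes at this neopentyl centre, so this is a less efficient reserve.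

**Step 6.** Boryl-copper insertion next to C7 may be sluggish, the allylcopper may be protonated at C11 (giving the allylic boronate), or the ligand may not control the face, since the substrate is far more hindered than the dienes on which the reaction is established.
- Fallback: from 7, epoxidation of the cis-disubstituted C8=C9 bond with (salen)MnCl [N,N′-bis(3,5-di-tert-butylsalicylidene)-1,2-cyclohexanediaminomanganese chloride, the antipode that puts oxygen on the required face] and NaOCl gives the vinyl epoxide F3. Hydrogenolysis with Pd2(dba)3, PBu3 and HCO2H/Et3N delivers hydride to C9 and gives the homoallylic alcohol F2. Appel bromination as above rejoins the route at 11.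

**Step 8.** Zinc may reduce or eliminate the homoallylic bromide, or acetolysis of the hindered epoxide may outrun iodide opening.
- Fallback: remove the mask before bromine is introduced. From 9, the low-valent tungsten reagent from WCl6 and n-BuLi (THF, −78 °C → rt) deoxygenates the epoxide to the boronate F4. Addition of 3,5-(CF3)2C6H3Li gives the boronate complex F5, and NBS at −78 °C gives the bromide with inversion, rejoining the route at 13.

**Step 9.** Facial selectivity may be poor or inverted (bromonium ion syn to C11), or the ring A alkene may compete. The face argument rests on a conformational model and not on a rigid steric bias.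

**Further compounds**

F1 | step 1 | (4aS,9aR)-1,1,4a,7-tetramethyl-2,3,4,5,6,9-hexahydrobenzo[7]annulen-9a-ol (widdrol) | CC1=CC[C@@]2(O)C(C)(C)CCC[C@@]2(C)CC1
F2 | step 7 | (2S,3R,6S,8S)-2,3-epoxy-3,7,7,11-tetramethylspiro[5.5]undec-10-en-8-ol | CC1=CC[C@H](O)C(C)(C)[C@]12CC[C@@]3(C)O[C@H]3C2
F3 | step 6 | (2S,3R,6S,8R,9S)-2,3:8,9-diepoxy-3,7,7,11-tetramethylspiro[5.5]undec-10-ene | CC1=C[C@@H]4O[C@@H]4C(C)(C)[C@]12CC[C@@]3(C)O[C@H]3C2
F4 | step 8 | 2-[(6R,8S)-3,7,7,11-tetramethylspiro[5.5]undeca-2,10-dien-8-yl]-4,4,5,5-tetramethyl-1,3,2-dioxaborolane | CC1=CC[C@H](B3OC(C)(C)C(C)(C)O3)C(C)(C)[C@]12CCC(C)=CC2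
F5 | step 8 | lithium [3,5-bis(trifluoromethyl)phenyl][(6R,8S)-3,7,7,11-tetramethylspiro[5.5]undeca-2,10-dien-8-yl](pinacolato)borate | [Li+].CC1=CC[C@H]([B-]3(OC(C)(C)C(C)(C)O3)c4cc(cc(c4)C(F)(F)F)C(F)(F)F)C(C)(C)[C@]12CCC(C)=CC2
A1 | alternative 1 | tert-butyl 2-bromo-3-[8-(2-methylbut-3-en-2-yl)-1,4-dioxaspiro[4.5]decan-8-yl]-3-oxopropanoate | CC(C)(C)OC(=O)C(Br)C(=O)C1(CCC2(CC1)OCCO2)C(C)(C)C=C
A2 | alternative 1 | tert-butyl (10S,12R)-12-bromo-13,13-dimethyl-9-oxo-1,4-dioxadispiro[4.2.5.2]pentadecane-10-carboxylate | CC(C)(C)OC(=O)[C@H]1C[C@@H](Br)C(C)(C)C2(CCC3(CC2)OCCO3)C1=O
A3 | alternative 2 | 4-[(3Z,5Z)-6-bromo-2-methylhepta-3,5-dien-2-yl]phenol | C/C(Br)=C/C=C\C(C)(C)c1ccc(O)cc1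
A4 | alternative 2 | 7,7,11-trimethylspiro[5.5]undeca-1,4,8,10-tetraen-3-one | CC1=CC=CC(C)(C)C12C=CC(=O)C=C2
A5 | alternative 3 | 4,4'-[(5R)-5-bromo-2,6,6-trimethylcyclohex-2-ene-1,1-diyl]di(butan-2-one) | CC1=CC[C@@H](Br)C(C)(C)C1(CCC(C)=O)CCC(C)=O
A6 | alternative 3 | 1-[(2S,3S,6S,8R)-8-bromo-3-hydroxy-3,7,7,11-tetramethylspiro[5.5]undec-10-en-2-yl]ethan-1-one | CC1=CC[C@@H](Br)C(C)(C)[C@]12CC[C@](C)(O)[C@@H](C(C)=O)C2
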